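Do not read these flasks by their substrate. Partner, charged at 0.80 equiv, is the limiting reagent, so product stops at 80.0% of the substrate charged and 20.0% of the substrate stays behind.

common to all: substrate 0.10 M; free catalyst 0.2 mol%

| run | partner | added ligand | remark | time |
|---|---|---|---|---|
| midnight | 0.80 equiv | 0.36 mM | run made earlier |  |
| autumn | 0.80 equiv | 0.60 mM | run made earlier |  |
| green | 0.800 equiv | 0.15 mM |  | 4.0 min |
| teal | 0.800 equiv | 0.20 mM |  | 4.0 min |
| ochre | 0.800 equiv | 0.30 mM |  | 4.0 min |
| blue | 0.800 equiv | 0.50 mM |  | 4.0 min |
| grey | 0.800 equiv | 0.80 mM |  | 4.0 min |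

| run | time / min | product / % | substrate / % |
|---|---|---|---|
| midnight | 0.500 | 14.6 | 85.7 |
| midnight | 1.00 | 27.0 | 72.6 |
| midnight | 1.50 | 37.8 | 61.9 |
| midnight | 2.50 | 54.9 | 46.9 |
| midnight | 3.00 | 60.1 | 40.3 |
| autumn | 0.250 | 7.1 | 92.4 |
| autumn | 0.667 | 17.6 | 82.0 |
| autumn | 1.33 | 32.6 | 66.8 |
| autumn | 2.00 | 43.4 | 55.9 |
| autumn | 3.00 | 57.4 | 42.9 |

(scatter of a reading: 0.5 percentage points)

- amount of product at the end, in percent of the substrate charged for green, teal, ochre, blue, grey, in this order
- how the row runs (falls, then rises / falls all the way / rises all the way / hardly changes / rises, then falls)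

- "hardly changes" means that all values lie within two and a half points (for a concentration: within two and a half percent of the largest)

Climb the ladder from its fastest rung. The catalyst charge of 0.2 mol% is hardly any of the substrate, and at the first midnight reading, 0.500 min, product and substrate already sum to 100.3%, so no visible amount is held up on the catalyst.

On the next rung, take the partner left as the concentration that sets the order; this is my own reckoning. The last midnight reading gives 2.16 min for the partner clock τ, the time in which the partner left falls by the factor e. The last autumn reading gives 2.37 min. The first midnight reading gives a longer clock, 2.48 min, so in midnight τ shortens along the run, and I use the last readings, which stand nearest the asked time.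

From midnight to autumn, τ grows by 0.217 min for 0.240 mM more added ligand. This is a reading from two points, so it carries their scatter. Draw the straight line through them for the other flasks: green gets 1.97 min and grey 2.55 min.

The top rung is the asked time, 4.0 min, which is about twice green's clock. Product is then the cap times one minus exp(−t/τ). My row is 69.5%, 69.0%, 68.1%, 66.1%, 63.3%, falling from green to grey.

The forecast reads 62%, 72%, 71%, 70%, 67.5%, and its shape is: rises, then falls. At the low end it says “I assume the complex is the active species”, and there my green stands higher than its value.

The flask gives 69.9%, 69.5%, 68.7%, 67.1%, 64.5%: falls all the way.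

    free catalyst + added ligand ⇌ idle complex, settled at all times (K = 2300 M⁻¹)
    catalyst intermediate D → free catalyst + product (k = 18.9 s⁻¹)
    catalyst intermediate C ⇌ released group + catalyst intermediate D (K = 7.10 M, k = 265 s⁻¹)
    partner + catalyst intermediate B ⇌ catalyst intermediate C (K = 19.0 M⁻¹, k = 63.1 M⁻¹ s⁻¹)
    catalyst intermediate A → catalyst intermediate B (k = 52.9 s⁻¹)
    substrate + free catalyst ⇌ catalyst intermediate A (K = 16.3 M⁻¹, k = 212 M⁻¹ s⁻¹)

At 4.00 min the idle complex holds 3.35% of the catalyst in green and 18.6% in grey. Run the clock on to the partner left at that time, as a share of its charge: green's line gives 13.1% and the flask holds 13%, while grey's line gives 20.8% and the flask holds 19%.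

The readings are simulated from invented constants.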